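The oxepane (O1, methyl-bearing quaternary C2, acetoxylated C3, C4, C5, alkylidene C6, C7) is disconnected at O1–C2. An ether oxygen on a tertiary carbon next to an oxygenated C3 is the imprint of a hydroxyl opening a trisubstituted epoxide at its substituted end. One acid-catalysed 7-endo cyclisation therefore forms O1–C2, closes the seven-membered ring, sets C2 by inversion and liberates the C3 hydroxyl. Its precursor is an acyclic (E)-allylic alcohol carrying a (2R,3R)-epoxide from a Shi epoxidation, with the second allylic oxygen already the target acetate and the Roche-ester-derived terminus a silyl ether. The β,γ-unsaturated ketone is added last by allylboration and oxidation.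

Key step: step 14

Remarks on the chemistry:
- The ring locants O1, C2 (quaternary), C3 (oxygenated), C4, C5, C6 (alkylidene) and C7 are also used for the chain atoms that become these ring atoms.
- Stereochemical bookkeeping: the epoxide must be R at both carbons, because ring closure inverts C2 to S and leaves C3 as R. The (S)-Roche ester gives the (R)-configured side-chain methine when its hydroxyl end is silylated and its ester end is extended. The (Z)-iodoalkene becomes the (E)-alkene of the chain by a change of priorities only. With these assignments the structures are consistent and no correction is needed.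
- Assumption: the D-fructose-derived Shi ketone, both silyl chlorides and 2-isopropoxy-4,4,5,5-tetramethyl-1,3,2-dioxaborolane are taken as commercial reagents.

**Route**

Step 1
Reactants: 1 methyl (S)-3-hydroxy-2-methylpropanoate
Product: 2 methyl (S)-3-[(tert-butyldiphenylsilyl)oxy]-2-methylpropanoate
Conditions: TBDPSCl, imidazole, CH2Cl2, 0 °C to rt
Reagents that add atoms: tert-butyl(chloro)diphenylsilane, CC(C)(C)[Si](Cl)(c1ccccc1)c1ccccc1
Why: Imidazole-assisted silylation of the primary hydroxyl (silyl ether formation) is fast and does not touch the ester or the adjacent stereocentre.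

Step 2
Reactants: 2 methyl (S)-3-[(tert-butyldiphenylsilyl)oxy]-2-methylpropanoate
Product: 3 (R)-3-[(tert-butyldiphenylsilyl)oxy]-2-methylpropan-1-ol
Conditions: i-Bu2AlH (2.5 equiv), CH2Cl2, −78 to 0 °C; aq. potassium sodium tartrate
Reagents that add atoms: none
Why: Reduction of the ester to the primary alcohol with a dialkylaluminium hydride at low temperature (ester reduction) leaves the silyl ether in place and does not epimerise the methine, whose descriptor becomes R only because the priorities change.

Step 3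
Reactants: 3 (R)-3-[(tert-butyldiphenylsilyl)oxy]-2-methylpropan-1-ol
Product: 4 (S)-tert-butyl(3-iodo-2-methylpropoxy)diphenylsilane
Conditions: PPh3, I2, imidazole, CH2Cl2, 0 °C to rt
Reagents that add atoms: iodine, II
Why: Appel-type iodination converts the primary alcohol into the iodide by substitution at CH2, one carbon away from the stereocentre.

Step 4
Reactants: 4 (S)-tert-butyl(3-iodo-2-methylpropoxy)diphenylsilane; 5 (4-bromobut-1-yn-1-yl)trimethylsilane
Product: 7 (R)-tert-butyl{[2-methyl-7-(trimethylsilyl)hept-6-yn-1-yl]oxy}diphenylsilane, via Me3SiC≡CCH2CH2MgBr 6 (not isolated)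
Conditions: 5 (2 equiv), Mg, THF, rt to 40 °C; then 4, Li2CuCl4 (5 mol %), THF, −20 °C to rt
Reagents that add atoms: none
Why: Copper-catalysed coupling of an alkyl Grignard reagent with a primary alkyl iodide (Kochi-type C(sp3)–C(sp3) coupling) joins the two fragments, the silyl-capped alkyne and the silyl ether being inert to the Grignard reagent and the stereocentre not being involved.

Step 5
Reactants: 7 (R)-tert-butyl{[2-methyl-7-(trimethylsilyl)hept-6-yn-1-yl]oxy}diphenylsilane
Product: 8 (R)-tert-butyl[(2-methylhept-6-yn-1-yl)oxy]diphenylsilane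
Conditions: K2CO3, MeOH, rt
Reagents that add atoms: none
Why: Base-catalysed methanolysis cleaves the C(sp)–SiMe3 bond (alkyne protodesilylation) far faster than the hindered TBDPS ether.

Step 6
Reactants: 8 (R)-tert-butyl[(2-methylhept-6-yn-1-yl)oxy]diphenylsilane
Product: 11 (3E,8R)-9-[(tert-butyldiphenylsilyl)oxy]-4,8-dimethylnon-3-en-1-ol, via alkenyl(dimethyl)alane 9 (not isolated), via lithium alkenyl(butyl)dimethylalanate 10 (not isolated)
Conditions: AlMe3 (3 equiv), Cp2ZrCl2 (0.3 equiv), CH2Cl2, 0 °C to rt; volatiles removed; n-BuLi, hexane, −78 to 0 °C; oxirane, THF, 0 °C to rt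
Reagents that add atoms: trimethylaluminium, C[Al](C)C; oxirane, C1CO1
Why: Zirconium-catalysed carboalumination (Negishi carboalumination) adds methyl and aluminium syn across the terminal alkyne with methyl on the internal carbon, and the alanate made with n-BuLi opens oxirane with retention at the alkenyl carbon, so the (E)-trisubstituted alkene is fixed by the syn addition.

Step 7
Reactants: 11 (3E,8R)-9-[(tert-butyldiphenylsilyl)oxy]-4,8-dimethylnon-3-en-1-ol
Product: 12 tert-butyl{[(2R,6E)-9-iodo-2,6-dimethylnon-6-en-1-yl]oxy}diphenylsilane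
Conditions: PPh3, I2, imidazole, CH2Cl2, 0 °C
Reagents that add atoms: iodine, II
Why: Appel-type iodination of the primary homoallylic alcohol gives the iodide needed for zinc insertion without disturbing the alkene geometry.

Step 8
Reactants: 13 but-2-yne-1,4-diol
Product: 14 4-[(tert-butyldimethylsilyl)oxy]but-2-yn-1-ol
Conditions: 13 (4 equiv), TBSCl (1 equiv), imidazole, DMF, 0 °C to rt
Reagents that add atoms: tert-butyl(chloro)dimethylsilane, CC(C)(C)[Si](C)(C)Cl
Why: Monosilylation of a symmetrical diol used in excess (statistical protection) gives the mono-ether, the water-soluble diol being removed by extraction.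

Step 9
Reactants: 14 4-[(tert-butyldimethylsilyl)oxy]but-2-yn-1-ol
Product: 16 (Z)-4-[(tert-butyldimethylsilyl)oxy]-3-iodobut-2-en-1-ol, via cyclic sodium alkenylalanate 15 (not isolated)
Conditions: NaAlH2(OCH2CH2OMe)2, THF, 0 °C to rt; then I2, THF, −78 to 0 °C
Reagents that add atoms: iodine, II
Why: Hydroxyl-directed trans-hydroalumination of the propargylic alcohol delivers hydride to the near alkyne carbon and aluminium to the far one within a five-membered alanate, and iodinolysis with retention gives the (Z)-iodoalkene in which the two oxygens are already differentiated.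

Step 10
Reactants: 16 (Z)-4-[(tert-butyldimethylsilyl)oxy]-3-iodobut-2-en-1-ol
Product: 17 (Z)-4-[(tert-butyldimethylsilyl)oxy]-3-iodobut-2-en-1-yl acetate
Conditions: Ac2O, pyridine, DMAP (cat.), CH2Cl2, 0 °C
Reagents that add atoms: acetic anhydride, CC(=O)OC(C)=O
Why: Acylation of the primary allylic alcohol under nucleophilic catalysis (esterification) installs the acetate that the target carries at this position.

Step 11
Reactants: 12 tert-butyl{[(2R,6E)-9-iodo-2,6-dimethylnon-6-en-1-yl]oxy}diphenylsilane; 17 (Z)-4-[(tert-butyldimethylsilyl)oxy]-3-iodobut-2-en-1-yl acetate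
Product: 19 (2E,6E,11R)-3-{[(tert-butyldimethylsilyl)oxy]methyl}-12-[(tert-butyldiphenylsilyl)oxy]-7,11-dimethyldodeca-2,6-dien-1-yl acetate, via alkylzinc iodide 18 (not isolated)
Conditions: Zn dust (activated with BrCH2CH2Br and Me3SiCl), LiCl, THF, 40 °C; then 17 (1.2 equiv), PdCl2(dppf) (5 mol %), THF, rt
Reagents that add atoms: none
Why: Negishi coupling, in which zinc inserts into the primary C–I bond and zerovalent palladium formed from PdCl2(dppf) adds to the C(sp2)–I bond much faster than it ionises the allylic acetate, so that transmetalation and reductive elimination join C5 to C6 with retention of the alkene geometry.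

Step 12
Reactants: 19 (2E,6E,11R)-3-{[(tert-butyldimethylsilyl)oxy]methyl}-12-[(tert-butyldiphenylsilyl)oxy]-7,11-dimethyldodeca-2,6-dien-1-yl acetate
Product: 20 (2E)-3-{[(tert-butyldimethylsilyl)oxy]methyl}-5-[(2R,3R)-3-{(4R)-5-[(tert-butyldiphenylsilyl)oxy]-4-methylpentyl}-3-methyloxiran-2-yl]pent-2-en-1-yl acetate
Conditions: D-fructose-derived Shi ketone (1,2:4,5-di-O-isopropylidene-β-D-erythro-hexo-2,3-diulo-2,6-pyranose, 0.3 equiv), KHSO5 (as 2KHSO5·KHSO4·K2SO4), K2CO3, Bu4NHSO4, MeCN–(MeO)2CH2–aq. Na2B4O7 buffer, 0 °C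
Reagents that add atoms: potassium peroxymonosulfate, [K+].[O-]S(=O)(=O)OO
Why: Shi epoxidation, in which the chiral dioxirane generated from the D-fructose-derived ketone attacks the electron-rich trialkyl-substituted alkene through a spiro transition state and should give the epoxide that is R at both carbons (reagent control), while the second alkene is deactivated by its two allylic C–O bonds.

Step 13
Reactants: 20 (2E)-3-{[(tert-butyldimethylsilyl)oxy]methyl}-5-[(2R,3R)-3-{(4R)-5-[(tert-butyldiphenylsilyl)oxy]-4-methylpentyl}-3-methyloxiran-2-yl]pent-2-en-1-yl acetate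
Product: 21 (2E)-5-[(2R,3R)-3-{(4R)-5-[(tert-butyldiphenylsilyl)oxy]-4-methylpentyl}-3-methyloxiran-2-yl]-3-(hydroxymethyl)pent-2-en-1-yl acetate
Conditions: HF·pyridine, pyridine, THF, 0 °C
Reagents that add atoms: none
Why: Desilylation with pyridine-buffered HF·pyridine (fluoride-mediated silyl ether cleavage) removes the unhindered primary allylic TBS group well before the bulkier TBDPS ether and should leave the epoxide and the acetate intact.

Step 14
Reactants: 21 (2E)-5-[(2R,3R)-3-{(4R)-5-[(tert-butyldiphenylsilyl)oxy]-4-methylpentyl}-3-methyloxiran-2-yl]-3-(hydroxymethyl)pent-2-en-1-yl acetate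
Product: 22 (2S,3R,6E)-6-(2-acetoxyethylidene)-2-{(4R)-5-[(tert-butyldiphenylsilyl)oxy]-4-methylpentyl}-2-methyloxepan-3-ol
Conditions: camphor-10-sulfonic acid (0.1 equiv), CH2Cl2 (0.01 M), 0 °C
Reagents that add atoms: none
Why: Protonation of the epoxide oxygen by the sulfonic acid weakens the C2–O bond, because the methyl- and alkyl-substituted C2 carries most of the developing positive charge, and the C7 hydroxyl then attacks C2 from the face opposite the departing oxygen. The closest known reaction type is the acid-promoted endo-selective cyclisation of hydroxy epoxides at the tertiary carbon of trisubstituted epoxides. The oxepane closes in the 7-endo-tet mode (endo with respect to the epoxide C–O bond that breaks), the competing mode being 6-exo attack at C3. The new stereocentre at C2 is fixed by the (R)-configured epoxide carbon through inversion to (S), while C3 keeps its C–O bond and its (R) configuration, so both ring stereocentres trace back to the Shi epoxidation. The step needs regioselectivity for C2 over C3, which the C2 methyl group secures electronically, and chemoselectivity, which the substrate secures by offering a single free hydroxyl, an alkene deactivated by two allylic oxygens, an acetate held away from the hydroxyl by the (E) geometry and a silylated side-chain terminus; high dilution suppresses intermolecular opening.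

Step 15
Reactants: 22 (2S,3R,6E)-6-(2-acetoxyethylidene)-2-{(4R)-5-[(tert-butyldiphenylsilyl)oxy]-4-methylpentyl}-2-methyloxepan-3-ol
Product: 23 (2S,3R,6E)-6-(2-acetoxyethylidene)-2-{(4R)-5-[(tert-butyldiphenylsilyl)oxy]-4-methylpentyl}-2-methyloxepan-3-yl acetate
Conditions: Ac2O, pyridine, DMAP, CH2Cl2, rt
Reagents that add atoms: acetic anhydride, CC(=O)OC(C)=O
Why: DMAP-catalysed acetylation (esterification) of the secondary C3 hydroxyl, hindered by the neighbouring quaternary centre but the only free hydroxyl, proceeds with retention since the C–O bond is not broken.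

Step 16
Reactants: 23 (2S,3R,6E)-6-(2-acetoxyethylidene)-2-{(4R)-5-[(tert-butyldiphenylsilyl)oxy]-4-methylpentyl}-2-methyloxepan-3-yl acetate
Product: 24 (2S,3R,6E)-6-(2-acetoxyethylidene)-2-[(4R)-5-hydroxy-4-methylpentyl]-2-methyloxepan-3-yl acetate
Conditions: HF·pyridine, THF, 0 °C to rt
Reagents that add atoms: none
Why: HF·pyridine cleaves the remaining primary TBDPS ether (fluoride-mediated desilylation) under conditions that leave both acetates, the allylic ether linkage and the alkene untouched.

Step 17
Reactants: 25 2,3-dimethylbut-1-ene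
Product: 27 4,4,5,5-tetramethyl-2-(3-methyl-2-methylidenebutyl)-1,3,2-dioxaborolane, via 2-isopropylallylpotassium 26 (not isolated)
Conditions: n-BuLi, KOtBu, hexane, 0 °C to rt; then i-PrOB(pin), THF, −78 °C to rt
Reagents that add atoms: 2-isopropoxy-4,4,5,5-tetramethyl-1,3,2-dioxaborolane, CC(C)OB1OC(C)(C)C(C)(C)O1
Why: Allylic metalation with the n-BuLi/KOtBu superbase removes a proton from the methyl group in preference to the tertiary allylic C–H, and the symmetrical 2-isopropylallyl anion is trapped at boron by the isopropoxyboronate (metalation–borylation).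

Step 18
Reactants: 24 (2S,3R,6E)-6-(2-acetoxyethylidene)-2-[(4R)-5-hydroxy-4-methylpentyl]-2-methyloxepan-3-yl acetate
Product: 28 (2S,3R,6E)-6-(2-acetoxyethylidene)-2-methyl-2-[(4R)-4-methyl-5-oxopentyl]oxepan-3-yl acetate
Conditions: Dess–Martin periodinane, NaHCO3, CH2Cl2, 0 °C to rt
Reagents that add atoms: none
Why: Dess–Martin oxidation of the primary alcohol under bicarbonate buffering gives the α-methyl aldehyde without epimerisation or loss of the acetates, and the aldehyde is used at once.

Step 19
Reactants: 28 (2S,3R,6E)-6-(2-acetoxyethylidene)-2-methyl-2-[(4R)-4-methyl-5-oxopentyl]oxepan-3-yl acetate; 27 4,4,5,5-tetramethyl-2-(3-methyl-2-methylidenebutyl)-1,3,2-dioxaborolane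
Product: 30 (2S,3R,6E)-6-(2-acetoxyethylidene)-2-[(4R,5RS)-5-hydroxy-4,8-dimethyl-7-methylidenenonyl]-2-methyloxepan-3-yl acetate, via pinacol borate ester 29 (not isolated)
Conditions: 27 (1.5 equiv), toluene, rt to 40 °C; aqueous work-up
Reagents that add atoms: none
Why: Allylboration of the aldehyde through a closed six-membered transition state proceeds under neutral conditions with allyl transposition, so the α-stereocentre and both acetates survive, and the new carbinol centre is formed as a mixture that is erased in the next step.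

Step 20
Reactants: 30 (2S,3R,6E)-6-(2-acetoxyethylidene)-2-[(4R,5RS)-5-hydroxy-4,8-dimethyl-7-methylidenenonyl]-2-methyloxepan-3-yl acetate
Product: 31 (2S,3R,6E)-6-(2-acetoxyethylidene)-2-[(4R)-4,8-dimethyl-7-methylidene-5-oxononyl]-2-methyloxepan-3-yl acetate
Conditions: Dess–Martin periodinane, NaHCO3, CH2Cl2, 0 °C
Reagents that add atoms: none
Why: Buffered Dess–Martin oxidation of the homoallylic alcohol gives the β,γ-unsaturated ketone under neutral conditions that should neither move the 1,1-disubstituted alkene into conjugation nor epimerise the α-methyl centre.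

**Compound list**

1 | methyl (S)-3-hydroxy-2-methylpropanoate | COC(=O)[C@@H](C)CO | starting material
2 | methyl (S)-3-[(tert-butyldiphenylsilyl)oxy]-2-methylpropanoate | CC(C)(C)[Si](c1ccccc1)(c1ccccc1)OC[C@H](C)C(=O)OC | intermediate
3 | (R)-3-[(tert-butyldiphenylsilyl)oxy]-2-methylpropan-1-ol | CC(C)(C)[Si](c1ccccc1)(c1ccccc1)OC[C@H](C)CO | intermediate
4 | (S)-tert-butyl(3-iodo-2-methylpropoxy)diphenylsilane | CC(C)(C)[Si](c1ccccc1)(c1ccccc1)OC[C@H](C)CI | intermediate
5 | (4-bromobut-1-yn-1-yl)trimethylsilane | C[Si](C)(C)C#CCCBr | starting material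
6 | [4-(trimethylsilyl)but-3-yn-1-yl]magnesium bromide (not isolated) | C[Si](C)(C)C#CCC[Mg]Br | intermediate
7 | (R)-tert-butyl{[2-methyl-7-(trimethylsilyl)hept-6-yn-1-yl]oxy}diphenylsilane | CC(C)(C)[Si](c1ccccc1)(c1ccccc1)OC[C@H](C)CCCC#C[Si](C)(C)C | intermediate
8 | (R)-tert-butyl[(2-methylhept-6-yn-1-yl)oxy]diphenylsilane | CC(C)(C)[Si](c1ccccc1)(c1ccccc1)OC[C@H](C)CCCC#C | intermediate
9 | dimethyl{(1E,6R)-7-[(tert-butyldiphenylsilyl)oxy]-2,6-dimethylhept-1-en-1-yl}alane (not isolated) | CC(C)(C)[Si](c1ccccc1)(c1ccccc1)OC[C@H](C)CCC/C(C)=C/[Al](C)C | intermediate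
10 | lithium butyl{(1E,6R)-7-[(tert-butyldiphenylsilyl)oxy]-2,6-dimethylhept-1-en-1-yl}dimethylalanate (not isolated) | CC(C)(C)[Si](c1ccccc1)(c1ccccc1)OC[C@H](C)CCC/C(C)=C/[Al-](C)(C)CCCC.[Li+] | intermediate
11 | (3E,8R)-9-[(tert-butyldiphenylsilyl)oxy]-4,8-dimethylnon-3-en-1-ol | CC(C)(C)[Si](c1ccccc1)(c1ccccc1)OC[C@H](C)CCC/C(C)=C/CCO | intermediate
12 | tert-butyl{[(2R,6E)-9-iodo-2,6-dimethylnon-6-en-1-yl]oxy}diphenylsilane | CC(C)(C)[Si](c1ccccc1)(c1ccccc1)OC[C@H](C)CCC/C(C)=C/CCI | intermediate
13 | but-2-yne-1,4-diol | OCC#CCO | starting material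
14 | 4-[(tert-butyldimethylsilyl)oxy]but-2-yn-1-ol | OCC#CCO[Si](C)(C)C(C)(C)C | intermediate
15 | sodium 2,2-bis(2-methoxyethoxy)-3-{[(tert-butyldimethylsilyl)oxy]methyl}-2,5-dihydro-1,2-oxaaluminol-2-uide, the cyclic alkenylalanate (not isolated) | [Na+].COCCO[Al-]1(OCCOC)OCC=C1CO[Si](C)(C)C(C)(C)C | intermediate
16 | (Z)-4-[(tert-butyldimethylsilyl)oxy]-3-iodobut-2-en-1-ol | OC/C=C(\I)CO[Si](C)(C)C(C)(C)C | intermediate
17 | (Z)-4-[(tert-butyldimethylsilyl)oxy]-3-iodobut-2-en-1-yl acetate | CC(=O)OC/C=C(\I)CO[Si](C)(C)C(C)(C)C | intermediate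
18 | {(3E,8R)-9-[(tert-butyldiphenylsilyl)oxy]-4,8-dimethylnon-3-en-1-yl}zinc iodide (not isolated) | CC(C)(C)[Si](c1ccccc1)(c1ccccc1)OC[C@H](C)CCC/C(C)=C/CC[Zn]I | intermediate
19 | (2E,6E,11R)-3-{[(tert-butyldimethylsilyl)oxy]methyl}-12-[(tert-butyldiphenylsilyl)oxy]-7,11-dimethyldodeca-2,6-dien-1-yl acetate | CC(C)(C)[Si](c1ccccc1)(c1ccccc1)OC[C@H](C)CCC/C(C)=C/CC/C(CO[Si](C)(C)C(C)(C)C)=C\COC(C)=O | intermediate
20 | (2E)-3-{[(tert-butyldimethylsilyl)oxy]methyl}-5-[(2R,3R)-3-{(4R)-5-[(tert-butyldiphenylsilyl)oxy]-4-methylpentyl}-3-methyloxiran-2-yl]pent-2-en-1-yl acetate | CC(C)(C)[Si](c1ccccc1)(c1ccccc1)OC[C@H](C)CCC[C@@]1(C)O[C@@H]1CC/C(CO[Si](C)(C)C(C)(C)C)=C\COC(C)=O | intermediate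
21 | (2E)-5-[(2R,3R)-3-{(4R)-5-[(tert-butyldiphenylsilyl)oxy]-4-methylpentyl}-3-methyloxiran-2-yl]-3-(hydroxymethyl)pent-2-en-1-yl acetate | CC(C)(C)[Si](c1ccccc1)(c1ccccc1)OC[C@H](C)CCC[C@@]1(C)O[C@@H]1CC/C(CO)=C\COC(C)=O | intermediate
22 | (2S,3R,6E)-6-(2-acetoxyethylidene)-2-{(4R)-5-[(tert-butyldiphenylsilyl)oxy]-4-methylpentyl}-2-methyloxepan-3-ol | CC(C)(C)[Si](c1ccccc1)(c1ccccc1)OC[C@H](C)CCC[C@]1(C)OC/C(=C/COC(C)=O)CC[C@H]1O | intermediate
23 | (2S,3R,6E)-6-(2-acetoxyethylidene)-2-{(4R)-5-[(tert-butyldiphenylsilyl)oxy]-4-methylpentyl}-2-methyloxepan-3-yl acetate | CC(C)(C)[Si](c1ccccc1)(c1ccccc1)OC[C@H](C)CCC[C@]1(C)OC/C(=C/COC(C)=O)CC[C@H]1OC(C)=O | intermediate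
24 | (2S,3R,6E)-6-(2-acetoxyethylidene)-2-[(4R)-5-hydroxy-4-methylpentyl]-2-methyloxepan-3-yl acetate | OC[C@H](C)CCC[C@]1(C)OC/C(=C/COC(C)=O)CC[C@H]1OC(C)=O | intermediate
25 | 2,3-dimethylbut-1-ene | C=C(C)C(C)C | starting material
26 | (3-methyl-2-methylidenebutyl)potassium, the 2-isopropylallylpotassium (not isolated) | CC(C)C(=C)C[K] | intermediate
27 | 4,4,5,5-tetramethyl-2-(3-methyl-2-methylidenebutyl)-1,3,2-dioxaborolane | CC(C)C(=C)CB1OC(C)(C)C(C)(C)O1 | intermediate
28 | (2S,3R,6E)-6-(2-acetoxyethylidene)-2-methyl-2-[(4R)-4-methyl-5-oxopentyl]oxepan-3-yl acetate | O=C[C@H](C)CCC[C@]1(C)OC/C(=C/COC(C)=O)CC[C@H]1OC(C)=O | intermediate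
29 | pinacol borate ester of 30, boron on the new carbinol oxygen (not isolated) | C=C(CC(OB1OC(C)(C)C(C)(C)O1)[C@H](C)CCC[C@]2(C)OC/C(=C/COC(C)=O)CC[C@H]2OC(C)=O)C(C)C | intermediate
30 | (2S,3R,6E)-6-(2-acetoxyethylidene)-2-[(4R,5RS)-5-hydroxy-4,8-dimethyl-7-methylidenenonyl]-2-methyloxepan-3-yl acetate | C=C(CC(O)[C@H](C)CCC[C@]1(C)OC/C(=C/COC(C)=O)CC[C@H]1OC(C)=O)C(C)C | intermediate
31 | (2S,3R,6E)-6-(2-acetoxyethylidene)-2-[(4R)-4,8-dimethyl-7-methylidene-5-oxononyl]-2-methyloxepan-3-yl acetate (CNP0582730.1) | C=C(CC(=O)[C@H](C)CCC[C@]1(C)OC/C(=C/COC(C)=O)CC[C@H]1OC(C)=O)C(C)C | target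

**Step count**

Total step count: 20 (the vinyl iodide branch, steps 8–10, and the boronate preparation, step 17, included).
Longest linear sequence: 16 steps (steps 1–7, 11–16 and 18–20).

**Steps most likely to fail**

Step 14. The hydroxyl may close onto the secondary carbon C3 (6-exo), or the protonated epoxide may rearrange by hydride shift before it is trapped. The fallback separates C–O bond formation at C2 from ring closure. It sets out from 21: MnO2 in CH2Cl2 oxidises the allylic alcohol to the epoxy enal F1. Dilute aqueous HClO4 in THF then lets water, present in large excess and free of any ring-size bias, open the epoxide at C2 with inversion. The resulting (2S,3R)-diol condenses with the aldehyde to the 6,8-dioxabicyclo[3.2.1]octane acetal F2, completed with pyridinium p-toluenesulfonate and MgSO4 if needed. i-Bu2AlH in CH2Cl2 (−78 to 0 °C) should coordinate the less hindered acetal oxygen on C3 and cleave the C7–O bond to that oxygen reductively, the known regiochemistry by which such bicyclic acetals give oxepan-3-ols. It reduces the acetate at the same time, giving the oxepane diol F3. Ac2O, pyridine and DMAP acetylate both hydroxyls, and the route is rejoined at 23.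

Step 11. Zerovalent palladium may ionise the allylic acetate of 17 or of the product, so that the alkylzinc reagent is consumed by allyl–alkyl coupling or protonolysis. The fallback runs the coupling with no allylic ester in the molecule. It sets out from 16: 4-methoxybenzyl trichloroacetimidate with catalytic camphor-10-sulfonic acid gives the 4-methoxybenzyl ether F4. Negishi coupling of F4 with 18 under the catalyst of step 11 gives the diene ether F5. DDQ in wet CH2Cl2 at 0 °C removes the benzyl-type ether to give the allylic alcohol F6, and Ac2O with pyridine returns to the route at 19.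

Step 13. Fluoride may fail to discriminate cleanly between the two silyl ethers, or the HF medium may open the epoxide. The fallback changes the order, so that the selective desilylation is done before the epoxide exists. It sets out from 19: catalytic camphor-10-sulfonic acid in MeOH–CH2Cl2 at 0 °C, where a TBDPS ether is far more stable than a primary TBS ether, gives the dienol F7. Shi epoxidation of F7 under the conditions of step 12 should again select the trialkyl-substituted alkene, the allylic-alcohol alkene remaining the electron-poorer one, and delivers 21, where the route is rejoined.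

**Further compounds**

F1 | step 14 | (2E)-5-[(2R,3R)-3-{(4R)-5-[(tert-butyldiphenylsilyl)oxy]-4-methylpentyl}-3-methyloxiran-2-yl]-3-formylpent-2-en-1-yl acetate (epoxy enal) | CC(C)(C)[Si](c1ccccc1)(c1ccccc1)OC[C@H](C)CCC[C@@]1(C)O[C@@H]1CC/C(C=O)=C\COC(C)=O
F2 | step 14 | 6,8-dioxabicyclo[3.2.1]octane acetal in which the former C7 aldehyde carbon is bonded to the C2 and C3 oxygens, with the (E)-2-acetoxyethylidene group on C6 | CC(C)(C)[Si](c1ccccc1)(c1ccccc1)OC[C@H](C)CCC[C@]1(C)O[C@@H]2/C(=C/COC(C)=O)CC[C@H]1O2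
F3 | step 14 | (2S,3R,6E)-2-{(4R)-5-[(tert-butyldiphenylsilyl)oxy]-4-methylpentyl}-6-(2-hydroxyethylidene)-2-methyloxepan-3-ol (oxepane diol) | CC(C)(C)[Si](c1ccccc1)(c1ccccc1)OC[C@H](C)CCC[C@]1(C)OC/C(=C/CO)CC[C@H]1O
F4 | step 11 | (Z)-tert-butyl({2-iodo-4-[(4-methoxybenzyl)oxy]but-2-en-1-yl}oxy)dimethylsilane | COc1ccc(COC/C=C(\I)CO[Si](C)(C)C(C)(C)C)cc1
F5 | step 11 | tert-butyl{[(2R,6E,10E)-10-{[(tert-butyldimethylsilyl)oxy]methyl}-12-[(4-methoxybenzyl)oxy]-2,6-dimethyldodeca-6,10-dien-1-yl]oxy}diphenylsilane | CC(C)(C)[Si](c1ccccc1)(c1ccccc1)OC[C@H](C)CCC/C(C)=C/CC/C(CO[Si](C)(C)C(C)(C)C)=C\COCc1ccc(OC)cc1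
F6 | step 11 | (2E,6E,11R)-3-{[(tert-butyldimethylsilyl)oxy]methyl}-12-[(tert-butyldiphenylsilyl)oxy]-7,11-dimethyldodeca-2,6-dien-1-ol | CC(C)(C)[Si](c1ccccc1)(c1ccccc1)OC[C@H](C)CCC/C(C)=C/CC/C(CO[Si](C)(C)C(C)(C)C)=C\CO
F7 | step 13 | (2E,6E,11R)-12-[(tert-butyldiphenylsilyl)oxy]-3-(hydroxymethyl)-7,11-dimethyldodeca-2,6-dien-1-yl acetate | CC(C)(C)[Si](c1ccccc1)(c1ccccc1)OC[C@H](C)CCC/C(C)=C/CC/C(CO)=C\COC(C)=O
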